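**Assumptions:** the stereocentre in the target SMILES is read as (R). (Z)-1-Bromo-2-methoxyethene is not counted as a catalogue compound and is made in step 4.

**Retrosynthetic overview**
- Target ⇐ tert-butyl-protected hydroxyquinone (acidolysis) ⇐ hydroquinone (oxidation).
- The only ring made is the six-membered ring: thermal 4π-electrocyclic opening of a 4-hydroxy-4-[(Z)-2-methoxyvinyl]cyclobutenone to a dienylketene, then 6π-electrocyclisation. The four-membered ring is bought as di-tert-butyl squarate.
- Cyclobutenone ⇐ 3-alkyl-4-tert-butoxycyclobutenedione + (Z)-2-methoxyvinyllithium (from methyl vinyl ether).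
- Side chain: C–C bond between the squarate and a β-lithio alkoxide from (R)-1-chlorotridecan-2-ol ⇐ (R)-epichlorohydrin + n-decylmagnesium bromide; the stereocentre is bought and never touched.

**Route**

Step 1
Reactants: 1 (R)-epichlorohydrin; 2 n-decylmagnesium bromide
Product: 3 (R)-1-chlorotridecan-2-ol
Conditions: CuI (5 mol %), THF, −40 → 0 °C; aq. NH4Cl
Reagents that add atoms: none
Why: Copper-catalysed Grignard opening of the epoxide (SN2 at the unsubstituted ring carbon, faster than chloride displacement at low temperature) leaves the bought stereocentre untouched, so 3 is (R) like 1 because CH2Cl still outranks the new alkyl arm.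

Step 2
Reactants: 3 (R)-1-chlorotridecan-2-ol; 4 di-tert-butyl squarate
Product: 6 squarate adduct 2,3-di-tert-butoxy-4-hydroxy-4-[(2R)-2-hydroxytridecyl]cyclobut-2-en-1-one, via dilithio alkoxide 5 (not isolated)
Conditions: n-BuLi (1.0 equiv), THF, −78 °C; LiC10H8 (2.0 equiv), −78 °C, 4 h; then 4, −78 °C; aq. NH4Cl
Reagents that add atoms: none
Why: O-deprotonation and reductive chlorine–lithium exchange give a β-oxido alkyllithium (Barluenga–Yus type reagent, slow to lose Li2O at −78 °C) that adds 1,2 to one squarate carbonyl (Liebeskind–Moore squarate chemistry); the carbinol stereocentre is a spectator (5 is formally S only through a priority change) and the new ring carbinol centre forms as an epimer mixture that is erased in step 3.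

Step 3
Reactants: 6 squarate adduct
Product: 9 acetoxy dione (2R)-1-(2-tert-butoxy-3,4-dioxocyclobut-1-en-1-yl)tridecan-2-yl acetate, via secondary acetate 7 (not isolated), via tertiary trifluoroacetate 8 (not isolated)
Conditions: Ac2O (1.2 equiv), pyridine, DMAP (cat.), CH2Cl2, 0 °C; then (CF3CO)2O, 0 °C → rt; aq. NaHCO3
Reagents that add atoms: acetic anhydride, CC(=O)OC(C)=O
Why: Acetylation is selective for the secondary over the hindered tertiary hydroxyl, and trifluoroacetylation of the latter triggers the standard squarate-adduct-to-cyclobutenedione rearrangement (ionisation to the alkoxy-stabilised cyclobutenyl cation, loss of the tert-butyl cation as isobutene), so the acetate of the target is in place before a free hydroxyl could attack the dione; no stereocentre is formed.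

Step 4
Reactants: 10 methyl vinyl ether
Product: 12 (Z)-1-bromo-2-methoxyethene, via dibromo ether 11 (not isolated)
Conditions: Br2, pentane, −78 °C; then PhNEt2, 95 °C, distil
Reagents that add atoms: bromine, BrBr
Why: Electrophilic bromine addition to the enol ether followed by amine-induced dehydrobromination through the activated α-bromo ether (E1-like) gives the 2-bromovinyl ether, mainly as the (Z)-isomer as for the well-known ethyl analogue; no stereocentre.

Step 5
Reactants: 12 (Z)-1-bromo-2-methoxyethene; 9 acetoxy dione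
Product: 14 cyclobutenone (2R)-1-{2-tert-butoxy-3-hydroxy-3-[(Z)-2-methoxyethenyl]-4-oxocyclobut-1-en-1-yl}tridecan-2-yl acetate, via (Z)-2-methoxyvinyllithium 13 (not isolated)
Conditions: t-BuLi (2.0 equiv), Et2O, −78 °C; then 9, THF, −78 °C, 15 min; aq. NH4Cl at −78 °C; used crude
Reagents that add atoms: none
Why: Bromine–lithium exchange with retention gives the chelation-stabilised (Z)-2-alkoxyvinyllithium (Lau–Schlosser/Wollenberg type reagent), which adds at −78 °C to the more electrophilic carbonyl of 9 (the one next to C–OtBu, not the vinylogous ester carbonyl and not the acetate); the new carbinol centre is an epimer mixture that becomes sp2 in step 6.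

Step 6
Reactants: 14 cyclobutenone
Product: 18 tert-butoxyquinone (2R)-1-(2-tert-butoxy-5-methoxy-3,6-dioxocyclohexa-1,4-dien-1-yl)tridecan-2-yl acetate, via dienylketene 15 (not isolated), via cyclohexadienone 16 (not isolated), via hydroquinone 17 (not isolated)
Conditions: PhMe, 110 °C, 1 h; then Ag2O, rt
Reagents that add atoms: none
Why: Moore rearrangement, in which conrotatory 4π-electrocyclic opening (hydroxyl rotates outward, vinyl inward) gives the dienylketene, 6π-electrocyclisation onto the sp ketene carbon forms the six-membered ring, tautomerisation gives the hydroquinone and Ag2O oxidises it to the quinone; the transient sp3 centre of 16 is lost on aromatisation and the acetate-bearing stereocentre is a spectator.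

Step 7
Reactants: 18 tert-butoxyquinone
Product: 19 target, (2R)-1-(2-hydroxy-5-methoxy-3,6-dioxocyclohexa-1,4-dien-1-yl)tridecan-2-yl acetate
Conditions: CF3CO2H, CH2Cl2, 0 °C → rt
Reagents that add atoms: none
Why: Acidolysis of the tert-butyl vinylogous ester (E1 loss of the tert-butyl cation as isobutene) frees the 2-hydroxyl under anhydrous conditions that leave the methyl vinylogous ester, the secondary acetate and the stereocentre untouched.

**Compound list**
1 | (R)-epichlorohydrin | ClC[C@H]1CO1 | starting material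
2 | n-decylmagnesium bromide | CCCCCCCCCC[Mg]Br | starting material
3 | (R)-1-chlorotridecan-2-ol | CCCCCCCCCCC[C@H](CCl)O | intermediate
4 | di-tert-butyl squarate (3,4-di-tert-butoxycyclobut-3-ene-1,2-dione) | CC(C)(C)OC1=C(OC(C)(C)C)C(=O)C1=O | starting material
5 | lithium (2S)-1-lithiotridecan-2-olate (same spatial arrangement as 3) | CCCCCCCCCCC[C@H](C[Li])O[Li] | intermediate (not isolated)
6 | 2,3-di-tert-butoxy-4-hydroxy-4-[(2R)-2-hydroxytridecyl]cyclobut-2-en-1-one (ring carbinol epimers) | CCCCCCCCCCC[C@H](CC1(O)C(OC(C)(C)C)=C(OC(C)(C)C)C1=O)O | intermediate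
7 | (2R)-1-(2,3-di-tert-butoxy-1-hydroxy-4-oxocyclobut-2-en-1-yl)tridecan-2-yl acetate | CCCCCCCCCCC[C@H](CC1(O)C(OC(C)(C)C)=C(OC(C)(C)C)C1=O)OC(C)=O | intermediate (not isolated)
8 | (2R)-1-[2,3-di-tert-butoxy-4-oxo-1-(trifluoroacetoxy)cyclobut-2-en-1-yl]tridecan-2-yl acetate | CCCCCCCCCCC[C@H](CC1(OC(=O)C(F)(F)F)C(OC(C)(C)C)=C(OC(C)(C)C)C1=O)OC(C)=O | intermediate (not isolated)
9 | (2R)-1-(2-tert-butoxy-3,4-dioxocyclobut-1-en-1-yl)tridecan-2-yl acetate | CCCCCCCCCCC[C@H](CC1=C(OC(C)(C)C)C(=O)C1=O)OC(C)=O | intermediate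
10 | methyl vinyl ether | COC=C | starting material
11 | 1,2-dibromo-1-methoxyethane (racemic) | COC(Br)CBr | intermediate (not isolated)
12 | (Z)-1-bromo-2-methoxyethene | CO/C=C\Br | intermediate
13 | (Z)-2-methoxyvinyllithium | CO/C=C\[Li] | intermediate (not isolated)
14 | (2R)-1-{2-tert-butoxy-3-hydroxy-3-[(Z)-2-methoxyethenyl]-4-oxocyclobut-1-en-1-yl}tridecan-2-yl acetate (ring carbinol epimers) | CCCCCCCCCCC[C@H](CC1=C(OC(C)(C)C)C(O)(/C=C\OC)C1=O)OC(C)=O | intermediate
15 | (3Z,5Z)-2-[(2R)-2-acetoxytridecyl]-3-tert-butoxy-4-hydroxy-6-methoxyhexa-1,3,5-trien-1-one | CCCCCCCCCCC[C@H](CC(=C=O)/C(OC(C)(C)C)=C(O)\C=C/OC)OC(C)=O | intermediate (not isolated)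
16 | (2R)-1-(2-tert-butoxy-3-hydroxy-5-methoxy-6-oxocyclohexa-1,3-dien-1-yl)tridecan-2-yl acetate (C5 epimers) | CCCCCCCCCCC[C@H](CC1=C(OC(C)(C)C)C(O)=CC(OC)C1=O)OC(C)=O | intermediate (not isolated)
17 | (2R)-1-(2-tert-butoxy-3,6-dihydroxy-5-methoxyphenyl)tridecan-2-yl acetate | CCCCCCCCCCC[C@H](Cc1c(OC(C)(C)C)c(O)cc(OC)c1O)OC(C)=O | intermediate (not isolated)
18 | (2R)-1-(2-tert-butoxy-5-methoxy-3,6-dioxocyclohexa-1,4-dien-1-yl)tridecan-2-yl acetate | CCCCCCCCCCC[C@H](CC1=C(OC(C)(C)C)C(=O)C=C(OC)C1=O)OC(C)=O | intermediate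
19 | (2R)-1-(2-hydroxy-5-methoxy-3,6-dioxocyclohexa-1,4-dien-1-yl)tridecan-2-yl acetate | CCCCCCCCCCC[C@H](CC1=C(O)C(=O)C=C(OC)C1=O)OC(C)=O | target

**Step count:** 7 steps in total. Longest linear sequence: 6 steps (1, 2, 3, 5, 6, 7); step 4 is a one-step side branch.

**Steps most likely to fail, each with a fallback**

Step 2 (making 5 and adding it to 4). Loss of Li2O to 1-tridecene, protonation, or electron transfer from residual naphthalenide to the easily reduced squarate can erode the yield. The fallback sets out from 3 and comes back at 6. The carbanion is reached by reductive cleavage of an epoxide C–O bond instead of a C–Cl bond and is delivered as a cerium reagent instead of a lithium reagent. Aqueous NaOH closes 3 to (R)-1,2-epoxytridecane F1. LiC20H26 (lithium 4,4'-di-tert-butylbiphenylide) in THF at −78 °C opens the epoxide at the unsubstituted carbon, and anhydrous CeCl3 converts the resulting β-lithio alkoxide into the dichlorocerium reagent F2. This reagent is neither basic nor reducing and adds 1,2 to 4; NH4Cl work-up gives 6.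

Step 5 (vinyllithium in the presence of the acetate and the acidic ring-CH2 next to it). Attack on the ester or deprotonation followed by loss of acetate would compete if the addition to the dione is not fast enough. The fallback sets out from 6 and comes back at 18. The acetate is kept away from the organolithium and put on after the ring is built. t-BuMe2SiCl/imidazole silylates the secondary hydroxyl of 6 to give silyl ether F3. (CF3CO)2O/pyridine gives the silyloxy dione F4, and 13 adds to give cyclobutenone F5. Thermolysis in toluene and Ag2O oxidation give the silyloxy quinone F6. HF·pyridine frees the alcohol F7, and Ac2O/pyridine/DMAP gives 18.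

Step 6 (ring opening and 6π closure of 14). The ring has to close onto the methoxy-bearing (Z)-terminus, which is sterically and electronically the less favourable end of the enol ether, and 14 itself is acid-sensitive. The fallback sets out from 4, uses 10 and 5, and comes back at 18. The order of the two carbanion additions is inverted so that the ring closes onto the unsubstituted terminus of a 1-methoxyvinyl group. 10 is lithiated with t-BuLi to 1-methoxyvinyllithium F8, which adds to 4, and Me3SiCl traps the alkoxide as silyl ether F9. 5 adds to the remaining carbonyl to give diol F10. Ac2O/pyridine and then (CF3CO)2O acetylate the secondary hydroxyl and ionise the new tertiary one; the cation is quenched by loss of the tert-butyl group from the remote oxygen, giving the transposed cyclobutenone F11. In F11 the alkyl and tert-butoxy groups have changed places relative to 14, which is what the 1-methoxyvinyl group needs to reach the same substitution pattern. Thermolysis in toluene gives the monosilylated hydroquinone F12, and Et3N·3HF followed by Ag2O gives 18.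

**Further compounds**
F1 | step 2 | (R)-1,2-epoxytridecane | CCCCCCCCCCC[C@@H]1CO1
F2 | step 2 | lithium (2R)-1-(dichloroceryl)tridecan-2-olate | CCCCCCCCCCC[C@H](C[Ce](Cl)Cl)O[Li]
F3 | step 5 | 2,3-di-tert-butoxy-4-[(2R)-2-(tert-butyldimethylsilyloxy)tridecyl]-4-hydroxycyclobut-2-en-1-one | CCCCCCCCCCC[C@H](CC1(O)C(OC(C)(C)C)=C(OC(C)(C)C)C1=O)O[Si](C)(C)C(C)(C)C
F4 | step 5 | 3-tert-butoxy-4-[(2R)-2-(tert-butyldimethylsilyloxy)tridecyl]cyclobut-3-ene-1,2-dione | CCCCCCCCCCC[C@H](CC1=C(OC(C)(C)C)C(=O)C1=O)O[Si](C)(C)C(C)(C)C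
F5 | step 5 | 3-tert-butoxy-2-[(2R)-2-(tert-butyldimethylsilyloxy)tridecyl]-4-hydroxy-4-[(Z)-2-methoxyethenyl]cyclobut-2-en-1-one | CCCCCCCCCCC[C@H](CC1=C(OC(C)(C)C)C(O)(/C=C\OC)C1=O)O[Si](C)(C)C(C)(C)C
F6 | step 5 | 2-tert-butoxy-3-[(2R)-2-(tert-butyldimethylsilyloxy)tridecyl]-5-methoxy-1,4-benzoquinone | CCCCCCCCCCC[C@H](CC1=C(OC(C)(C)C)C(=O)C=C(OC)C1=O)O[Si](C)(C)C(C)(C)C
F7 | step 5 | 2-tert-butoxy-3-[(2R)-2-hydroxytridecyl]-5-methoxy-1,4-benzoquinone | CCCCCCCCCCC[C@H](CC1=C(OC(C)(C)C)C(=O)C=C(OC)C1=O)O
F8 | step 6 | 1-methoxyvinyllithium | C=C(OC)[Li]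
F9 | step 6 | 2,3-di-tert-butoxy-4-(1-methoxyethenyl)-4-(trimethylsilyloxy)cyclobut-2-en-1-one | C=C(OC)C1(O[Si](C)(C)C)C(OC(C)(C)C)=C(OC(C)(C)C)C1=O
F10 | step 6 | 2,3-di-tert-butoxy-1-[(2R)-2-hydroxytridecyl]-4-(1-methoxyethenyl)-4-(trimethylsilyloxy)cyclobut-2-en-1-ol | CCCCCCCCCCC[C@H](CC1(O)C(OC(C)(C)C)=C(OC(C)(C)C)C1(O[Si](C)(C)C)C(OC)=C)O
F11 | step 6 | (2R)-1-[2-tert-butoxy-4-(1-methoxyethenyl)-3-oxo-4-(trimethylsilyloxy)cyclobut-1-en-1-yl]tridecan-2-yl acetate | CCCCCCCCCCC[C@H](CC1=C(OC(C)(C)C)C(=O)C1(O[Si](C)(C)C)C(OC)=C)OC(C)=O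
F12 | step 6 | (2R)-1-[2-tert-butoxy-3-hydroxy-5-methoxy-6-(trimethylsilyloxy)phenyl]tridecan-2-yl acetate | CCCCCCCCCCC[C@H](Cc1c(OC(C)(C)C)c(O)cc(OC)c1O[Si](C)(C)C)OC(C)=O
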